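**Plan**

- Retrosynthesis cuts two bonds around the ester: the O–CH2 bond at the benzylic carbon on ring B C6, and the bond from ring A C1 to the ester carbonyl carbon, which then comes from CO2.
- The enabling feature is that the ester C=O sits on ring A C1 between C2–O and C6–CH3, which shields it against acyl substitution, while its alcohol partner is a primary benzylic CH2 on ring B C6, open to SN2. The carbonyl is therefore put on as CO2 and the carboxylate oxygen is alkylated.
- Ring A piece: 2,5-dimethylresorcinol is MOM-protected and monobrominated. Ring B piece: 3,5-dihydroxy-4-methylbenzoic acid is MOM-protected, reduced, ortho-lithiated and carboxylated (ring B C1–CO2H), allylated and brominated at the benzylic carbon.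
- Forward order: both benzene rings come from the starting materials and no ring is formed. The two arenes and CO2 are joined in step 8, the four MOM ethers are then removed, and the allyl ester is cleaved last.
- Stereochemistry: the target has no stereocentre and no configured double bond, so nothing has to be set.

Key step: step 8

Remark: where CO2 meets a lithium alkoxide (step 5), the reversible O-carbonate is not drawn, because it reverts to the alcohol on acidification.

**Route**

Step 1
Reactants: 1 2,5-dimethylbenzene-1,3-diol
Product: 2 1,3-bis(methoxymethoxy)-2,5-dimethylbenzene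
Conditions: NaH (2.4 equiv), MOMCl (2.4 equiv), DMF, 0 °C to rt
Reagents that add atoms: chloromethyl methyl ether (MOMCl), COCCl
Why: Williamson-type O-alkylation of the bis-phenoxide with the hard electrophile MOMCl should give the bis-acetal, whose MOM groups later chelate the aryllithium and come off with acid.

Step 2
Reactants: 2 1,3-bis(methoxymethoxy)-2,5-dimethylbenzene
Product: 3 1-bromo-2,4-bis(methoxymethoxy)-3,6-dimethylbenzene
Conditions: NBS (1.0 equiv), MeCN, 0 °C, dark
Reagents that add atoms: N-bromosuccinimide, O=C1CCC(=O)N1Br
Why: Electrophilic aromatic bromination can only reach the two equivalent free ring positions, each ortho to one OMOM and para to the other, so one equivalent of NBS under ionic conditions should give the monobromide and leave the methyl groups alone.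

Step 3
Reactants: 4 3,5-dihydroxy-4-methylbenzoic acid
Product: 5 methoxymethyl 3,5-bis(methoxymethoxy)-4-methylbenzoate
Conditions: NaH (3.3 equiv), MOMCl (3.3 equiv), DMF, 0 °C to rt
Reagents that add atoms: chloromethyl methyl ether (MOMCl), COCCl
Why: O-alkylation of the carboxylate and both phenoxides in one operation should protect the phenols and turn the acid into an ester that hydride reduces easily.

Step 4
Reactants: 5 methoxymethyl 3,5-bis(methoxymethoxy)-4-methylbenzoate
Product: 6 [3,5-bis(methoxymethoxy)-4-methylphenyl]methanol
Conditions: LiAlH4, THF, 0 °C; then H2O, 15% aq. NaOH, H2O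
Reagents that add atoms: none
Why: LiAlH4 reduction of the ester should give the primary benzylic alcohol, while the aryl MOM acetals are inert to hydride.

Step 5
Reactants: 6 [3,5-bis(methoxymethoxy)-4-methylphenyl]methanol; 7 carbon dioxide
Product: 10 6-(hydroxymethyl)-2,4-bis(methoxymethoxy)-3-methylbenzoic acid, via aryllithium alkoxide 8 (not isolated), via dilithium carboxylate 9 (not isolated)
Conditions: n-BuLi (2.3 equiv), TMEDA, THF, −78 to 0 °C; dry CO2 gas, −78 °C to rt; cold 1 M HCl to pH 3, extraction, used without delay
Reagents that add atoms: none
Why: In this directed ortho-metalation the first equivalent of base forms the alkoxide and the second removes the ring hydrogen flanked by CH2OLi and OMOM (both such positions are equivalent and the two groups direct cooperatively), so carboxylation of the aryllithium and brief mild acidification should give the hydroxy acid with the MOM ethers intact.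

Step 6
Reactants: 10 6-(hydroxymethyl)-2,4-bis(methoxymethoxy)-3-methylbenzoic acid; 11 allyl bromide (3-bromoprop-1-ene)
Product: 13 allyl 6-(hydroxymethyl)-2,4-bis(methoxymethoxy)-3-methylbenzoate, via potassium carboxylate 12 (not isolated)
Conditions: KHCO3 (1.2 equiv), allyl bromide (1.5 equiv), DMF, rt
Reagents that add atoms: none
Why: SN2 alkylation of the carboxylate oxygen is insensitive to the two ortho substituents, and KHCO3 is too weak a base to deprotonate the benzylic alcohol, so neither ether formation nor base-driven lactonisation should compete.

Step 7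
Reactants: 13 allyl 6-(hydroxymethyl)-2,4-bis(methoxymethoxy)-3-methylbenzoate
Product: 14 allyl 6-(bromomethyl)-2,4-bis(methoxymethoxy)-3-methylbenzoate
Conditions: CBr4, PPh3, 2,6-lutidine, CH2Cl2, 0 °C; used promptly
Reagents that add atoms: carbon tetrabromide, BrC(Br)(Br)Br
Why: In the Appel reaction the primary benzylic alcohol is activated as an alkoxyphosphonium ion and displaced by bromide at 0 °C, and the lutidine buffer should protect the MOM acetals from traces of HBr.

Step 8
Reactants: 3 1-bromo-2,4-bis(methoxymethoxy)-3,6-dimethylbenzene; 7 carbon dioxide; 14 allyl 6-(bromomethyl)-2,4-bis(methoxymethoxy)-3-methylbenzoate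
Product: 17 allyl 6-({[2,4-bis(methoxymethoxy)-3,6-dimethylbenzoyl]oxy}methyl)-2,4-bis(methoxymethoxy)-3-methylbenzoate, via aryllithium 15 (not isolated), via lithium carboxylate 16 (not isolated)
Conditions: 3 (1.3 equiv), t-BuLi (2.5 equiv), THF, −78 °C; dry CO2 gas, −78 °C to rt; Ar purge; DMF, 14 (1.0 equiv), rt to 40 °C
Reagents that add atoms: none
Why: Bromine–lithium exchange on 3 with two equivalents of t-BuLi (the second destroys the tert-butyl bromide) gives aryllithium 15, whose ring A C1 adds to CO2 to form the C1–carboxyl bond of lithium benzoate 16; after the excess CO2 is swept out, the carboxylate oxygen displaces bromide from the benzylic CH2 of 14 in DMF (SN2) and forms the O–CH2 bond. The closest known reaction type is carboxylation of an organolithium followed by alkylation of the resulting carboxylate with an alkyl halide in a dipolar aprotic cosolvent, here run in one flask. No ring is closed and no stereocentre is formed. The selectivity needed is chemoselectivity, since no carbanion may meet the allyl ester or the bromide of 14; this is secured by the order of addition, by keeping t-BuLi just under two equivalents per 3, and by an exchange that leaves no alkyl bromide behind to compete for the carboxylate. The ortho substituents at C2 (OMOM) and C6 (CH3), which would slow acyl substitution at this carbonyl, also block a second aryllithium addition to 16 and do not hinder alkylation at the remote oxygen; 14 is the limiting component, so unreacted 16 is washed out as the acid.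

Step 9
Reactants: 17 allyl 6-({[2,4-bis(methoxymethoxy)-3,6-dimethylbenzoyl]oxy}methyl)-2,4-bis(methoxymethoxy)-3-methylbenzoate
Product: 18 allyl 6-{[(2,4-dihydroxy-3,6-dimethylbenzoyl)oxy]methyl}-2,4-dihydroxy-3-methylbenzoate
Conditions: HCl in MeOH (about 1 M), THF, rt to 40 °C
Reagents that add atoms: none
Why: Acid-catalysed acetal methanolysis should remove all four MOM ethers, and doing it while the ring B carboxyl is still an allyl ester keeps a free 2,4-dihydroxybenzoic acid (prone to decarboxylation and, next to the benzylic ester, to phthalide formation) out of the acidic medium, the two di-ortho-substituted esters being too hindered to transesterify.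

Step 10
Reactants: 18 allyl 6-{[(2,4-dihydroxy-3,6-dimethylbenzoyl)oxy]methyl}-2,4-dihydroxy-3-methylbenzoate
Product: 19 6-{[(2,4-dihydroxy-3,6-dimethylbenzoyl)oxy]methyl}-2,4-dihydroxy-3-methylbenzoic acid
Conditions: Pd(PPh3)4 (5 mol%), morpholine (5 equiv), THF, rt; cold 0.5 M HCl wash
Reagents that add atoms: none
Why: In this Tsuji–Trost-type deallylation zerovalent palladium ionises the allyl ester to a π-allyl complex that morpholine intercepts irreversibly, so the acid should be released at room temperature under near-neutral conditions that spare the benzylic ester and the free phenols, any allyl aryl ether formed in passing being cleaved by the same catalyst.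

**Compound list**

1 | 2,5-dimethylbenzene-1,3-diol | Cc1cc(O)c(C)c(O)c1 | starting material
2 | 1,3-bis(methoxymethoxy)-2,5-dimethylbenzene | Cc1cc(OCOC)c(C)c(OCOC)c1 | intermediate
3 | 1-bromo-2,4-bis(methoxymethoxy)-3,6-dimethylbenzene | Cc1cc(OCOC)c(C)c(OCOC)c1Br | intermediate
4 | 3,5-dihydroxy-4-methylbenzoic acid | Cc1c(O)cc(C(=O)O)cc1O | starting material
5 | methoxymethyl 3,5-bis(methoxymethoxy)-4-methylbenzoate | COCOC(=O)c1cc(OCOC)c(C)c(OCOC)c1 | intermediate
6 | [3,5-bis(methoxymethoxy)-4-methylphenyl]methanol | OCc1cc(OCOC)c(C)c(OCOC)c1 | intermediate
7 | carbon dioxide | O=C=O | starting material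
8 | lithium [2-lithio-3,5-bis(methoxymethoxy)-4-methylphenyl]methanolate | [Li]OCc1cc(OCOC)c(C)c(OCOC)c1[Li] | intermediate
9 | lithium 2,4-bis(methoxymethoxy)-3-methyl-6-[(lithiooxy)methyl]benzoate | [Li]OCc1cc(OCOC)c(C)c(OCOC)c1C(=O)O[Li] | intermediate
10 | 6-(hydroxymethyl)-2,4-bis(methoxymethoxy)-3-methylbenzoic acid | OCc1cc(OCOC)c(C)c(OCOC)c1C(=O)O | intermediate
11 | allyl bromide (3-bromoprop-1-ene) | C=CCBr | starting material
12 | potassium 6-(hydroxymethyl)-2,4-bis(methoxymethoxy)-3-methylbenzoate | OCc1cc(OCOC)c(C)c(OCOC)c1C(=O)[O-].[K+] | intermediate
13 | allyl 6-(hydroxymethyl)-2,4-bis(methoxymethoxy)-3-methylbenzoate | C=CCOC(=O)c1c(OCOC)c(C)c(OCOC)cc1CO | intermediate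
14 | allyl 6-(bromomethyl)-2,4-bis(methoxymethoxy)-3-methylbenzoate | C=CCOC(=O)c1c(OCOC)c(C)c(OCOC)cc1CBr | intermediate
15 | [2,4-bis(methoxymethoxy)-3,6-dimethylphenyl]lithium | Cc1cc(OCOC)c(C)c(OCOC)c1[Li] | intermediate
16 | lithium 2,4-bis(methoxymethoxy)-3,6-dimethylbenzoate | Cc1cc(OCOC)c(C)c(OCOC)c1C(=O)[O-].[Li+] | intermediate
17 | allyl 6-({[2,4-bis(methoxymethoxy)-3,6-dimethylbenzoyl]oxy}methyl)-2,4-bis(methoxymethoxy)-3-methylbenzoate | C=CCOC(=O)c1c(OCOC)c(C)c(OCOC)cc1COC(=O)c1c(C)cc(OCOC)c(C)c1OCOC | intermediate
18 | allyl 6-{[(2,4-dihydroxy-3,6-dimethylbenzoyl)oxy]methyl}-2,4-dihydroxy-3-methylbenzoate | C=CCOC(=O)c1c(O)c(C)c(O)cc1COC(=O)c1c(C)cc(O)c(C)c1O | intermediate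
19 | 6-{[(2,4-dihydroxy-3,6-dimethylbenzoyl)oxy]methyl}-2,4-dihydroxy-3-methylbenzoic acid | Cc1cc(O)c(C)c(O)c1C(=O)OCc1cc(O)c(C)c(O)c1C(=O)O | target

**Totals**

Total step count: 10. Longest linear sequence: 8 steps (4 to 19 through steps 3 to 10); the ring A branch adds steps 1 and 2.

**Steps most likely to fail**

Step 8. The lithium carboxylate may alkylate sluggishly as a tight ion pair, or adventitious proton sources may quench the aryllithium before carboxylation, leaving the benzylic bromide to decay by self-lactonisation. The fallback sets out from 3 and 13. Compound 3 is lithiated and carboxylated as before (through 15 and 16), but the mixture is then acidified with cold dilute HCl to pH 3 and 2,4-bis(methoxymethoxy)-3,6-dimethylbenzoic acid F1 is isolated by acid–base extraction. F1 and alcohol 13 are then joined by a Mitsunobu reaction (PPh3, diisopropyl azodicarboxylate, THF, 0 °C to rt). This again alkylates the carboxylate oxygen at the benzylic carbon, needs no bromide, and comes back to the route at 17.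

Step 5. Metalation may be incomplete or stray to the aryl methyl group, and acidification may cost MOM groups or cause uncontrolled lactonisation of the hydroxy acid. The fallback sets out from 6. NBS in MeCN at 0 °C should brominate the ring position next to the CH2OH group (ortho to one OMOM, para to the other) and give [2-bromo-3,5-bis(methoxymethoxy)-4-methylphenyl]methanol F2. Palladium-catalysed carbonylative lactonisation (PdCl2(PPh3)2, CO 1 atm, K2CO3, DMF, 80 °C) should then give 5,7-bis(methoxymethoxy)-6-methyl-2-benzofuran-1(3H)-one F3, a robust phthalide that can be purified. One equivalent of KOH in aqueous THF opens F3 to the potassium carboxylate 12, where the route is rejoined, and allyl bromide 11 in DMF gives 13 as in step 6.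

Step 7. The ester carbonyl may attack the activated benzylic carbon and close the phthalide with loss of the allyl group, and traces of HBr may cleave acetals. The fallback sets out from 13. Methanesulfonyl chloride, 2,4,6-trimethylpyridine and LiCl in DMF at 0 °C should give allyl 6-(chloromethyl)-2,4-bis(methoxymethoxy)-3-methylbenzoate F4 under buffered, chloride-rich conditions; the chloride is less prone to ionise. F4 then takes the place of 14 in step 8, with NaI added for in situ Finkelstein activation, and the route is rejoined at 17.

**Further compounds**

F1 | step 8 | 2,4-bis(methoxymethoxy)-3,6-dimethylbenzoic acid | Cc1cc(OCOC)c(C)c(OCOC)c1C(=O)O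
F2 | step 5 | [2-bromo-3,5-bis(methoxymethoxy)-4-methylphenyl]methanol | OCc1cc(OCOC)c(C)c(OCOC)c1Br
F3 | step 5 | 5,7-bis(methoxymethoxy)-6-methyl-2-benzofuran-1(3H)-one | O=C1OCc2cc(OCOC)c(C)c(OCOC)c12
F4 | step 7 | allyl 6-(chloromethyl)-2,4-bis(methoxymethoxy)-3-methylbenzoate | C=CCOC(=O)c1c(OCOC)c(C)c(OCOC)cc1CCl
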